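All runs are simulated from invented constants; scatter was added.

Q + X → E spends one Q for each E, so the Q charged is the ceiling of [E]; in Saturday's flask Q, at 250 mM against 500 mM of X, is the limiting reagent.

| flask | Q | X | time |
|---|---|---|---|
| Saturday's | 250 mM | 500 mM |  |
| Monday's | 150 mM | 400 mM |  |
| Friday's | 120 mM | 500 mM |  |
| Tuesday's | 250 mM | 500 mM | 110 h |

| Saturday's run: time / h | Saturday's run: [E] / mM | Monday's run: time / h | Monday's run: [E] / mM | Friday's run: time / h | Friday's run: [E] / mM |
|---|---|---|---|---|---|
| 0.76 | 2.4 | 0.76 | 2.0 | 0.76 | 2.4 |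
| 1.4 | 14.3 | 1.4 | 6.1 | 1.4 | 5.8 |
| 2.8 | 27.9 | 2.8 | 14.3 | 2.8 | 13.1 |
| 5.2 | 54.1 | 5.2 | 28.4 | 5.2 | 26.4 |
| 10 | 76.7 | 10 | 40.7 | 10 | 40.4 |
| 19 | 94.0 | 19 | 50.0 | 19 | 45.5 |

(readings scatter by 2 mM)

- Overall: Q + X -> E.
- Constant volume, constant temperature.
- "The second partner" is X.
- An order is taken over about fifteen percent of the charge, up and down.

1. reaction order in [X] at the outset, round the charge of the Saturday's run, defined at two percent of the Q turned into E
2. reaction order in [Q] at the outset, round the charge of the Saturday's run, defined at two percent of the Q turned into E (one fixed amount of E, the same in the runs compared)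
3. E in the Tuesday's run at 110 h, as a share of the Q charged

Saturday's last reading gives 37.6%: that is the end share s, the [E] at 19 h over the Q charged. The zero of your scale is a ratio of one between two runs at equal X, for then the yield does not follow the Q charged.

Friday's flask, with 120 mM of Q at Saturday's X, gives s = 37.9%, a ratio of 1.01 with a scatter of about 0.0488. Monday's flask, with 150 mM of Q and 400 mM of X, differs from Saturday's in both charges and gives 33.3%, less than Saturday's s.

Tuesday's flask repeats Saturday's charge, so my own reckoning for it at 110 h starts from s and lies somewhat above it, for Saturday's [E] still rose from 76.7 mM to 94.0 mM over its last stretch.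

The forecast stands higher than s, with 41%, order 0.7 in X and 0.9 in Q, holding of two possible causes of the flattening that “both predict a similar plateau”.

The flask gives 38.1% on Tuesday, 0.50 percentage points above s, with orders 0.61 in X and 0.67 in Q.

    Q + X → J (1.058 M⁻¹ h⁻¹)
    J → E (0.1951 h⁻¹)
    X → Oz (0.5256 h⁻¹)
    Q → Rx (0.3589 h⁻¹)

Over the first hours of Saturday's flask, Q + X → J ran beside X → Oz and Q → Rx, whose constants give lifetimes of 1.90 h for X and 2.79 h for Q against those losses. J → E ran alongside them, with a lifetime for J of 5.13 h, longer than both. On the scale of s, a quarter of the Q charged is 66.5% of Saturday's end share; Saturday's flask reached a quarter of its Q at 6.39 h, and Friday's flask a quarter of its own Q at 5.92 h.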